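(The earlier runs and the new flask were computed for an exercise; the scatter is artificial.)

Target present divided by substrate lost is a ratio of two amounts, and dividing it again by the partner charged puts no clock time into it. Here it is called the capture coefficient, a selectivity per unit of [partner] charged, and it is read at a stated moment of a run.

| flask | substrate | partner | temperature | remark | time |
|---|---|---|---|---|---|
| green | 1.1 M | 0.23 M | 35 °C | run made earlier |  |
| blue | 1.1 M | 0.43 M | 46 °C | run made earlier |  |
| teal | 1.1 M | 0.85 M | 35 °C | run made earlier |  |
| south-west | 1.1 M | 0.770 M |  | at 50 °C until 40 h, from then on at 30 °C | 3.0 d |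
| north-west | 1.1 M | 0.250 M |  | at 50 °C throughout | 3.0 d |

- green (time / d: target / %, substrate / %): 0.833: 0.4, 88.4; 1.67: 0.6, 80.3; 2.50: 2.2, 74.8; 4.00: 4.4, 67.5
- blue (time / h: target / %, substrate / %): 5.00: 0.5, 90.5; 12.0: 2.1, 83.2; 25.0: 5.8, 76.1; 40.0: 11.2, 69.8; 48.0: 12.7, 66.7
- teal (time / d: target / %, substrate / %): 0.333: 0, 95.1; 0.625: 0, 91.4; 1.25: 1.4, 84.3; 2.00: 4.6, 77.3; 4.00: 15.6, 63.7

(scatter of a reading: 0.3 percentage points)

- the flask that ends with the higher amount of target, in percent of the substrate charged, or "neither" when 2 percentage points or less lies between them (south-west / north-west / neither)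
- final target, as a percentage of the substrate charged, in south-west
- final target, as a percentage of the substrate charged, in north-west

- the numbers in the tables scatter by 0.3 percentage points (one standard deviation)

At the last readings at 35 °C, the green run gives 0.589 M⁻¹ and the teal run 0.506 M⁻¹, although their [partner] charges differ by a factor of 3.70. The blue run, hotter than both, reads 0.887 M⁻¹, and this capture coefficient is carried to the two flasks.

If each flask is taken to lose what the blue run had lost by its last reading, 33.3 % of its substrate, this estimate gives 22.7 % of target in south-west and 7.38 % in north-west. The gap of 15 percentage points is wider than the margin of 2 points, so south-west should end higher.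

The forecast also chose south-west, with 28.5 % there and 15.5 % in north-west, remarking of north-west that “the partner (only 23% of the charge) depletes”. The flasks give 25.3 % in south-west and 10.3 % in north-west, so south-west ends higher.

    substrate + target → side product A (k = 0.0140 M⁻¹ h⁻¹, Ea = 79.0 kJ mol⁻¹)
    substrate ⇌ open intermediate (K = 0.220, k = 0.0400 h⁻¹, Ea = 99.0 kJ mol⁻¹, ΔH = −55.0 kJ mol⁻¹)
    second intermediate → side product B (k = 0.0120 h⁻¹, Ea = 109 kJ mol⁻¹)
    partner → second intermediate (k = 0.0380 h⁻¹, Ea = 98.0 kJ mol⁻¹)
    open intermediate + second intermediate → target (k = 0.310 M⁻¹ h⁻¹, Ea = 77.0 kJ mol⁻¹)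
    (constants at 50 °C)

South-west has lost 48.0 % of its substrate at the end, and 11.2 % stands there as side product A, each unit of which counts as two. With that actual loss, 0.887 M⁻¹ reckons 32.8 % of target in south-west, against the 25.3 % found. Read at 12 d, south-west has lost 71.3 % of its substrate, so 0.887 M⁻¹ reckons 48.7 %, while that reading holds 35.1 %.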